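**Plan**

Numbering: ring C1 (chain), C2 (OH), C3 (OMe), C4 (OH), C5, C6; side chain C7, C8, C9 (ester carbonyl).
Enabling feature: ring atoms C6-C5-C4(O) and chain atoms C7-C8-C9(O) are the same three-carbon acrylate unit, both bonded to C1, and C2-C3(OMe) is a methoxyacetyl unit. An acyclic keto diester with two identical arms therefore holds every carbon of the target.
Retrosynthetic cuts: two hydrogens are first added back (arene to 2-methoxycyclohexane-1,3-dione), then C3-C4 is cut (Claisen), then C1-C6 and C1-C7 (two Michael additions to a C1 that temporarily carries CO2Me).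
Forward order: both arms are attached to C1, CO2Me is removed, the only ring closes at C3-C4, and the dione is silylated and dehydrogenated. The ester chain is never built separately.
Stereochemistry: the target has no stereocentre. The C1 centre in 3, 6, 7 and 8 is racemic and disappears on aromatisation.

Key step: step 3

Assumption: 7 is drawn as its C2 enol and 8 as the C2=C3/C4=C5 diene; the other enol tautomer or the C1=C2/C3=C4 diene would give the same arene 9.

**Step 1**
Reactants: 1 methyl 4-methoxyacetoacetate; 2 octadecyl acrylate (two equivalents)
Product: 4 dioctadecyl 4-(methoxyacetyl)-4-(methoxycarbonyl)heptanedioate, via mono-Michael adduct 3 (not isolated)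
Conditions: DBU (0.2 equiv), 2 (2.1 equiv), THF, 40 °C
Reagents that add atoms: none
Why: Two successive amidine-catalysed Michael additions of the doubly activated methylene (future C1) to the acrylate follow the chemistry used in acetoacetate-acrylate curing; DBU cannot transesterify, it is too weak to engage the methoxymethylene carbon, and 4 has no stereocentre because both arms are alike.

**Step 2**
Reactants: 4 dioctadecyl 4-(methoxyacetyl)-4-(methoxycarbonyl)heptanedioate
Product: 5 dioctadecyl 4-(2-methoxyacetyl)heptanedioate
Conditions: LiCl (3 equiv), H2O (2 equiv), DMSO, 150 °C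
Reagents that add atoms: none
Why: In this Krapcho demethoxycarbonylation chloride attacks the unhindered methyl group of the only ester whose carboxylate is beta-keto activated, CO2 is lost and water protonates the enolate, while the unactivated long-chain primary esters should stay intact.

**Step 3**
Reactants: 5 dioctadecyl 4-(2-methoxyacetyl)heptanedioate
Product: 7 octadecyl 3-(2-hydroxy-3-methoxy-4-oxocyclohex-2-en-1-yl)propanoate (racemic), via potassium enolate 6 (not isolated)
Conditions: KOC(CH3)3 (1.2 equiv), THF/t-BuOH, 0.03 M, 0 to 50 °C, Ar; then 1 M HCl, 0 °C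
Reagents that add atoms: none
Why: KOC(CH3)3 reversibly deprotonates the ketone at C3, the methylene flanked by the carbonyl and the methoxy group; this enolate adds to the ester carbonyl C4 of one arm, the tetrahedral adduct expels octadecanoxide, and that alkoxide at once deprotonates the new dione to 6. The reaction type is the intramolecular Claisen (Dieckmann-type) condensation that turns delta-keto esters into cyclohexane-1,3-diones. The single ring closes in the favoured 6-(enolendo)-exo-trig mode, since the enolate bond C2=C3 lies inside the new ring and the ester C=O outside it. C1 becomes a stereocentre because the two enantiotopic arms are differentiated without any control element, so 7 is racemic, which is harmless because C1 becomes trigonal in step 5. The closure must beat arm-to-arm Dieckmann condensation and enolisation towards C1: the C3 hydrogens are several pK units more acidic than those next to an ester, the C1 enolate could only close a four-membered ring, and every condensation is reversible under alkoxide while 6, the salt of a vinylogous acid, is the thermodynamic sink. Either arm gives the same product, and the arm left over is already the finished octadecyl propanoate chain.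

**Step 4**
Reactants: 7 octadecyl 3-(2-hydroxy-3-methoxy-4-oxocyclohex-2-en-1-yl)propanoate
Product: 8 octadecyl 3-[3-methoxy-2,4-bis(trimethylsilyloxy)cyclohexa-2,4-dien-1-yl]propanoate (racemic, used crude)
Conditions: TMSOTf (2.3 equiv), Et3N (3 equiv), CH2Cl2, 0 °C to rt; evaporation, pentane extraction, filtration under Ar
Reagents that add atoms: trimethylsilyl trifluoromethanesulfonate, C[Si](C)(C)OS(=O)(=O)C(F)(F)F
Why: Soft enolisation with silyl triflate and amine silylates the enol oxygen and then the remaining carbonyl with loss of a C5 proton, the standard way from cyclohexane-1,3-diones to 1,3-bis(silyloxy)cyclohexa-1,3-dienes; the isolated ester enolises far more slowly and the reagent is kept to a slight excess.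

**Step 5**
Reactants: 8 octadecyl 3-[3-methoxy-2,4-bis(trimethylsilyloxy)cyclohexa-2,4-dien-1-yl]propanoate
Product: 10 octadecyl 3-(2,4-dihydroxy-3-methoxyphenyl)propanoate (target), via bis(trimethylsilyl) aryl ether 9 (not isolated)
Conditions: DDQ (1.0 equiv), toluene, 0 °C to rt, filtration; then 1 M HCl, THF, 0 °C
Reagents that add atoms: none
Why: In this quinone dehydrogenation of a silyloxy cyclohexadiene, hydride abstraction from C6 gives a pentadienyl cation stabilised by both silyloxy groups, loss of the C1 proton gives arene 9 and erases the stereocentre, and cold dilute acid then hydrolyses the labile aryl trimethylsilyl ethers without touching the ester.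

**Compound list**

1 | methyl 4-methoxyacetoacetate | COCC(=O)CC(=O)OC | starting material
2 | octadecyl acrylate | CCCCCCCCCCCCCCCCCCOC(=O)C=C | starting material
3 | 1-methyl 5-octadecyl 2-(methoxyacetyl)pentanedioate (racemic mono-Michael adduct) | CCCCCCCCCCCCCCCCCCOC(=O)CCC(C(=O)OC)C(=O)COC | intermediate
4 | dioctadecyl 4-(methoxyacetyl)-4-(methoxycarbonyl)heptanedioate | CCCCCCCCCCCCCCCCCCOC(=O)CCC(CCC(=O)OCCCCCCCCCCCCCCCCCC)(C(=O)OC)C(=O)COC | intermediate
5 | dioctadecyl 4-(2-methoxyacetyl)heptanedioate | CCCCCCCCCCCCCCCCCCOC(=O)CCC(CCC(=O)OCCCCCCCCCCCCCCCCCC)C(=O)COC | intermediate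
6 | potassium enolate of 7 (racemic) | CCCCCCCCCCCCCCCCCCOC(=O)CCC1CCC(=O)C(OC)=C1[O-].[K+] | intermediate
7 | octadecyl 3-(2-hydroxy-3-methoxy-4-oxocyclohex-2-en-1-yl)propanoate (racemic, enol of the 1,3-dione) | CCCCCCCCCCCCCCCCCCOC(=O)CCC1CCC(=O)C(OC)=C1O | intermediate
8 | octadecyl 3-[3-methoxy-2,4-bis(trimethylsilyloxy)cyclohexa-2,4-dien-1-yl]propanoate (racemic) | CCCCCCCCCCCCCCCCCCOC(=O)CCC1CC=C(O[Si](C)(C)C)C(OC)=C1O[Si](C)(C)C | intermediate
9 | octadecyl 3-[3-methoxy-2,4-bis(trimethylsilyloxy)phenyl]propanoate | CCCCCCCCCCCCCCCCCCOC(=O)CCc1ccc(O[Si](C)(C)C)c(OC)c1O[Si](C)(C)C | intermediate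
10 | octadecyl 3-(2,4-dihydroxy-3-methoxyphenyl)propanoate | CCCCCCCCCCCCCCCCCCOC(=O)CCc1ccc(O)c(OC)c1O | target

Total step count: 5. Longest linear sequence: 5.

**Steps most likely to fail**

Step 3.
- Risk: unproductive enolisation towards the C1 methine may slow the closure, so that arm-to-arm Dieckmann condensation or intermolecular Claisen oligomerisation overtakes it.
- Fallback: the ring is closed before the methoxycarbonyl group is removed. The fallback sets out from 4, where C1 is quaternary, so the ketone can enolise only towards C3 and the geminal substitution favours folding.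
- Route: KOC(CH3)3 in THF, followed by cold acid, should give methyl 2-hydroxy-3-methoxy-1-[3-(octadecyloxy)-3-oxopropyl]-4-oxocyclohex-2-ene-1-carboxylate F1. A Krapcho demethoxycarbonylation with LiCl in wet DMSO at 130 °C then removes the ring ester and returns to the route at 7.

Step 5.
- Risk: the quinone may go on to oxidise the electron-rich arene or the benzylic position C7, or adventitious moisture may hydrolyse the diene back to the dione before it is oxidised.
- Fallback: silicon and quinone are both left out. The fallback sets out from 7 and uses the aerobic catalytic dehydrogenation of cyclic ketones: Pd(O2CCF3)2 (5 mol %), 2-(dimethylamino)pyridine, TsOH, O2 (1 atm), DMSO, 80 °C.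
- Mechanism: an enolate of divalent palladium forms at C5, beta-hydride elimination from C6 follows, the dienone tautomerises, and O2 reoxidises zerovalent palladium.
- It returns to the route directly at 10 and makes no new compound.

Step 2.
- Risk: at 150 °C the base generated in the flask may cleave the electrophilic methoxyacetyl ketone by a retro-Claisen process or saponify the octadecyl esters.
- Fallback: the activating ester is removed under neutral conditions by hydrogenolysis. The fallback sets out from 1.
- Route: transesterification with benzyl alcohol (DMAP, toluene, reflux, removal of methanol) should give benzyl 4-methoxy-3-oxobutanoate F2.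
- DBU-catalysed double Michael addition to 2 then passes through 1-benzyl 5-octadecyl 2-(methoxyacetyl)pentanedioate F3 to dioctadecyl 4-(benzyloxycarbonyl)-4-(methoxyacetyl)heptanedioate F4.
- Hydrogenolysis (H2, Pd/C, EtOAc/THF, rt) gives 2-(methoxyacetyl)-5-(octadecyloxy)-2-[3-(octadecyloxy)-3-oxopropyl]-5-oxopentanoic acid F5.
- This beta-keto acid loses CO2 on warming in toluene at 70 °C and returns to the route at 5.

**Further compounds**

F1 | step 3 | methyl 2-hydroxy-3-methoxy-1-[3-(octadecyloxy)-3-oxopropyl]-4-oxocyclohex-2-ene-1-carboxylate (racemic) | CCCCCCCCCCCCCCCCCCOC(=O)CCC1(C(=O)OC)CCC(=O)C(OC)=C1O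
F0 | step 5 | none | none
F2 | step 2 | benzyl 4-methoxy-3-oxobutanoate | COCC(=O)CC(=O)OCc1ccccc1
F3 | step 2 | 1-benzyl 5-octadecyl 2-(methoxyacetyl)pentanedioate (racemic) | CCCCCCCCCCCCCCCCCCOC(=O)CCC(C(=O)OCc1ccccc1)C(=O)COC
F4 | step 2 | dioctadecyl 4-(benzyloxycarbonyl)-4-(methoxyacetyl)heptanedioate | CCCCCCCCCCCCCCCCCCOC(=O)CCC(CCC(=O)OCCCCCCCCCCCCCCCCCC)(C(=O)OCc1ccccc1)C(=O)COC
F5 | step 2 | 2-(methoxyacetyl)-5-(octadecyloxy)-2-[3-(octadecyloxy)-3-oxopropyl]-5-oxopentanoic acid | CCCCCCCCCCCCCCCCCCOC(=O)CCC(CCC(=O)OCCCCCCCCCCCCCCCCCC)(C(=O)O)C(=O)COC
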